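## Retrosynthetic overview

1. The target comes from a bis-silyl ether by global desilylation. The 6β-isovalerate is made by α-face hydride reduction of a 6-ketone and acylation of the alkoxide in the same flask. The 7α-oxygen comes from α-face oxygenation of the Δ8-6-ketone dienolate.
2. The C9 side chain is attached by an sp3–sp2 Suzuki coupling of a C9 enol triflate with the 9-BBN adduct of (2E)-3-methylpenta-2,4-dien-1-ol.
3. The enol triflate comes from conjugate reduction and O-triflation of a trans-fused bicyclic enedione (rings A and B).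
4. Ring A is closed second, by a cation–enol cyclisation of a monocyclic 6-homoprenyl-2,6-dimethylcyclohex-2-ene-1,4-dione. Ring B is the original benzene ring.
5. The C10 quaternary centre comes from an enantioselective conjugate addition that desymmetrises 4,4-dimethoxy-3,5-dimethylcyclohexa-2,5-dienone, itself made by oxidative dearomatisation of 3,5-dimethylphenol.

Assumption: the three starting materials are bought, and the antipode of the chiral carbene ligand in step 2 is the one that gives the S quaternary centre (the other antipode is used if the sense is opposite).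

Atom labels C1–C20 below are labdane numbering.

## Route

Step 1
Reactants: 1 3,5-dimethylphenol
Product: 2 4,4-dimethoxy-3,5-dimethylcyclohexa-2,5-dien-1-one
Conditions: PhI(OAc)2 (2.2 equiv), MeOH, 0 °C → rt
Reagents that add atoms: methanol, CO
Why: Oxidative dearomatisation of a para-unsubstituted phenol (two successive two-electron oxidations with methanol capture at the para carbon) gives the achiral, mirror-symmetric quinone monoketal in which both enone β-carbons carry a methyl group.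

Step 2
Reactants: 2 4,4-dimethoxy-3,5-dimethylcyclohexa-2,5-dien-1-one; 3 5-bromo-2-methylpent-2-ene
Product: 6 (6S)-2,6-dimethyl-6-(4-methylpent-3-en-1-yl)cyclohex-2-ene-1,4-dione, via Grignard reagent 4 (not isolated), via ketal enone 5 (not isolated)
Conditions: 3, Mg, Et2O, rt; slow addition to 2, Cu(OTf)2 (5 mol %), (S)-3-(1-hydroxy-4-methylpentan-2-yl)-1-mesityl-4,5-dihydroimidazolium hexafluorophosphate (6 mol %), Et2O, −30 °C; then 1 M HCl, THF, rt
Reagents that add atoms: water, O
Why: Proposed new method: copper-catalysed asymmetric conjugate addition of an alkyl Grignard reagent to a β-methyl quinone monoketal, reasoned from the known copper–carbene additions of alkyl Grignard reagents to 3-methylcyclohex-2-enones (quaternary centres) and the known copper-catalysed desymmetrisation of 4,4-disubstituted cyclohexadienones; the chiral alkoxy-carbene cuprate complexes one of the two enantiotopic faces of an enone arm of 2 and delivers the homoprenyl group to its β-carbon, setting the future C10 as S, and aqueous acid then protonates the enolate and hydrolyses the ketal.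

Step 3
Reactants: 6 (6S)-2,6-dimethyl-6-(4-methylpent-3-en-1-yl)cyclohex-2-ene-1,4-dione
Product: 8 (4aS,8aS)-2,5,5,8a-tetramethyl-4a,5,6,7,8,8a-hexahydronaphthalene-1,4-dione (trans-fused), via cis-fused epimer 7 (not isolated)
Conditions: TfOH (10 mol %), CH2Cl2, −40 → 0 °C; then Et3N, DBU (20 mol %), rt
Reagents that add atoms: none
Why: Cation–olefin cyclisation with enol termination (intramolecular α-tert-alkylation of a ketone): Markovnikov protonation gives the tertiary C4 cation, which is captured in a six-membered closure by C5, the only enolisable carbon, and the kinetic cis product 7 epimerises at C5 (α to the C6 ketone) by α-face protonation anti to the angular methyl to the trans-decalin 8, the ring fusion of the 6-oxo-5α-terpenoids.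

Step 4
Reactants: 8 (4aS,8aS)-2,5,5,8a-tetramethyl-4a,5,6,7,8,8a-hexahydronaphthalene-1,4-dione
Product: 10 (4aS,8aS)-2,5,5,8a-tetramethyl-4-oxo-3,4,4a,5,6,7,8,8a-octahydronaphthalen-1-yl trifluoromethanesulfonate, via lithium enolate 9 (not isolated)
Conditions: LiBH(s-Bu)3 (1.05 equiv), THF, −78 °C; then N-(5-chloropyridin-2-yl)triflimide (1.2 equiv), −78 → 0 °C
Reagents that add atoms: N-(5-chloropyridin-2-yl)-1,1,1-trifluoro-N-(trifluoromethylsulfonyl)methanesulfonamide, FC(F)(F)S(=O)(=O)N(c1ccc(Cl)cn1)S(=O)(=O)C(F)(F)F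
Why: Conjugate reduction with enolate trapping: the bulky hydride adds to the unsubstituted enedione carbon C7 rather than the methyl-bearing C8, giving regiospecifically the C9 enolate (C10 has no hydrogen), which is O-triflated; no stereocentre is touched.

Step 5
Reactants: 11 (2E)-3-methylpent-2-en-4-yn-1-ol
Product: 12 (2E)-3-methylpenta-2,4-dien-1-ol
Conditions: H2 (1 atm, 1.0 equiv), Pd/CaCO3 poisoned with Pb(OAc)2, quinoline, EtOAc, rt
Reagents that add atoms: none
Why: Semi-hydrogenation of the terminal alkyne to the vinyl group leaves the E trisubstituted alkene, which becomes the C13 alkene of the target, unchanged.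

Step 6
Reactants: 10 (4aS,8aS)-2,5,5,8a-tetramethyl-4-oxo-3,4,4a,5,6,7,8,8a-octahydronaphthalen-1-yl trifluoromethanesulfonate; 12 (2E)-3-methylpenta-2,4-dien-1-ol
Product: 14 (4aS,8aS)-4-[(3E)-5-hydroxy-3-methylpent-3-en-1-yl]-3,4a,8,8-tetramethyl-4a,5,6,7,8,8a-hexahydronaphthalen-1(2H)-one, via bis-borane 13 (not isolated)
Conditions: 12 (1.5 equiv), 9-BBN-H (3.2 equiv), THF, 0 °C → rt; then 3 M aq. K3PO4, 10, Pd(OAc)2 (5 mol %), SPhos (10 mol %), THF, 60 °C
Reagents that add atoms: none
Why: B-alkyl Suzuki–Miyaura coupling: 9-BBN caps the hydroxyl and hydroborates only the terminal vinyl group at its CH2 end (anti-Markovnikov), and the alkylborane couples with the hindered enol triflate to form the C9–C11 bond and the tetrasubstituted C8=C9 alkene; any base-induced shift of this alkene into conjugation is harmless because step 7 passes through the common dienolate.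

Step 7
Reactants: 14 (4aS,8aS)-4-[(3E)-5-hydroxy-3-methylpent-3-en-1-yl]-3,4a,8,8-tetramethyl-4a,5,6,7,8,8a-hexahydronaphthalen-1(2H)-one
Product: 17 (2S,4aS,8aS)-3,4a,8,8-tetramethyl-4-{(3E)-3-methyl-5-[(triethylsilyl)oxy]pent-3-en-1-yl}-2-[(triethylsilyl)oxy]-4a,5,6,7,8,8a-hexahydronaphthalen-1(2H)-one, via dipotassium dienolate 15 (not isolated), via dipotassium dialkoxide 16 (not isolated)
Conditions: KN(SiMe3)2 (2.3 equiv), THF, −78 °C; 3-phenyl-2-(phenylsulfonyl)-1,2-oxaziridine (1.3 equiv), −78 °C; then Et3SiCl (3 equiv), −78 → 0 °C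
Reagents that add atoms: 3-phenyl-2-(phenylsulfonyl)-1,2-oxaziridine, O=S(=O)(c1ccccc1)N1OC1c1ccccc1; chlorotriethylsilane, CC[Si](Cl)(CC)CC
Why: Enolate α-hydroxylation with a sulfonyloxaziridine: deprotonation at the doubly activated C7 gives the extended dienolate, which is oxygenated at its α-carbon from the α face (axial attack, anti to the C10 and C4β methyl groups) to set 7α-O, and silylation in the same flask protects both oxygens and stops ketol isomerisation.

Step 8
Reactants: 17 (2S,4aS,8aS)-3,4a,8,8-tetramethyl-4-{(3E)-3-methyl-5-[(triethylsilyl)oxy]pent-3-en-1-yl}-2-[(triethylsilyl)oxy]-4a,5,6,7,8,8a-hexahydronaphthalen-1(2H)-one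
Product: 19 (1S,2S,4aS,8aS)-3,4a,8,8-tetramethyl-4-{(3E)-3-methyl-5-[(triethylsilyl)oxy]pent-3-en-1-yl}-2-[(triethylsilyl)oxy]-1,2,4a,5,6,7,8,8a-octahydronaphthalen-1-yl 3-methylbutanoate, via lithium alkoxide 18 (not isolated)
Conditions: LiBHEt3 (1.5 equiv), THF, −78 → 0 °C; then 3-methylbutanoyl chloride (4 equiv), DMAP (0.2 equiv), 0 °C → rt
Reagents that add atoms: 3-methylbutanoyl chloride, CC(C)CC(=O)Cl
Why: Reductive acylation: the β face of the C6 ketone is blocked by the syn-axial C10 and C4β methyl groups, so hydride enters from the α face and gives the axial 6β-alkoxide, which is acylated as its lithium salt; the trans-diaxial 6β-O/7α-O arrangement rules out silyl or acyl migration.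

Step 9
Reactants: 19 (1S,2S,4aS,8aS)-3,4a,8,8-tetramethyl-4-{(3E)-3-methyl-5-[(triethylsilyl)oxy]pent-3-en-1-yl}-2-[(triethylsilyl)oxy]-1,2,4a,5,6,7,8,8a-octahydronaphthalen-1-yl 3-methylbutanoate
Product: 20 (1S,2S,4aS,8aS)-2-hydroxy-4-[(3E)-5-hydroxy-3-methylpent-3-en-1-yl]-3,4a,8,8-tetramethyl-1,2,4a,5,6,7,8,8a-octahydronaphthalen-1-yl 3-methylbutanoate (CNP0173680.1)
Conditions: HF·pyridine, pyridine/THF, 0 °C → rt
Reagents that add atoms: none
Why: Fluoride-mediated cleavage of both triethylsilyl ethers under buffered conditions leaves the hindered 6β-ester and all four stereocentres untouched.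

## Compound list

1 | 3,5-dimethylphenol | Cc1cc(C)cc(O)c1 | starting material
2 | 4,4-dimethoxy-3,5-dimethylcyclohexa-2,5-dien-1-one | COC1(OC)C(C)=CC(=O)C=C1C | intermediate
3 | 5-bromo-2-methylpent-2-ene | CC(C)=CCCBr | starting material
4 | (4-methylpent-3-en-1-yl)magnesium bromide | CC(C)=CCC[Mg]Br | intermediate
5 | (5S)-4,4-dimethoxy-3,5-dimethyl-5-(4-methylpent-3-en-1-yl)cyclohex-2-en-1-one | COC1(OC)C(C)=CC(=O)C[C@]1(C)CCC=C(C)C | intermediate
6 | (6S)-2,6-dimethyl-6-(4-methylpent-3-en-1-yl)cyclohex-2-ene-1,4-dione | CC1=CC(=O)C[C@](C)(CCC=C(C)C)C1=O | intermediate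
7 | (4aR,8aS)-2,5,5,8a-tetramethyl-4a,5,6,7,8,8a-hexahydronaphthalene-1,4-dione (cis-fused) | CC1=CC(=O)[C@@H]2C(C)(C)CCC[C@]2(C)C1=O | intermediate
8 | (4aS,8aS)-2,5,5,8a-tetramethyl-4a,5,6,7,8,8a-hexahydronaphthalene-1,4-dione (trans-fused) | CC1=CC(=O)[C@H]2C(C)(C)CCC[C@]2(C)C1=O | intermediate
9 | lithium (4aS,8aS)-2,5,5,8a-tetramethyl-4-oxo-3,4,4a,5,6,7,8,8a-octahydronaphthalen-1-olate | CC1=C([O-])[C@@]2(C)CCCC(C)(C)[C@@H]2C(=O)C1.[Li+] | intermediate
10 | (4aS,8aS)-2,5,5,8a-tetramethyl-4-oxo-3,4,4a,5,6,7,8,8a-octahydronaphthalen-1-yl trifluoromethanesulfonate | CC1=C(OS(=O)(=O)C(F)(F)F)[C@@]2(C)CCCC(C)(C)[C@@H]2C(=O)C1 | intermediate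
11 | (2E)-3-methylpent-2-en-4-yn-1-ol | C#C/C(C)=C/CO | starting material
12 | (2E)-3-methylpenta-2,4-dien-1-ol | C=C/C(C)=C/CO | intermediate
13 | 9-{(3E)-5-[(9-borabicyclo[3.3.1]nonan-9-yl)oxy]-3-methylpent-3-en-1-yl}-9-borabicyclo[3.3.1]nonane | B1(CC/C(C)=C/COB2C3CCCC2CCC3)C2CCCC1CCC2 | intermediate
14 | (4aS,8aS)-4-[(3E)-5-hydroxy-3-methylpent-3-en-1-yl]-3,4a,8,8-tetramethyl-4a,5,6,7,8,8a-hexahydronaphthalen-1(2H)-one | CC1=C(CC/C(C)=C/CO)[C@@]2(C)CCCC(C)(C)[C@@H]2C(=O)C1 | intermediate
15 | dipotassium (4aS,8aS)-3,4a,8,8-tetramethyl-4-[(3E)-3-methyl-5-oxidopent-3-en-1-yl]-4a,5,6,7,8,8a-hexahydronaphthalen-1-olate | CC1=C(CC/C(C)=C/C[O-])[C@@]2(C)CCCC(C)(C)[C@@H]2C([O-])=C1.[K+].[K+] | intermediate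
16 | dipotassium (2S,4aS,8aS)-3,4a,8,8-tetramethyl-4-[(3E)-3-methyl-5-oxidopent-3-en-1-yl]-1-oxo-1,2,4a,5,6,7,8,8a-octahydronaphthalen-2-olate | CC1=C(CC/C(C)=C/C[O-])[C@@]2(C)CCCC(C)(C)[C@@H]2C(=O)[C@H]1[O-].[K+].[K+] | intermediate
17 | (2S,4aS,8aS)-3,4a,8,8-tetramethyl-4-{(3E)-3-methyl-5-[(triethylsilyl)oxy]pent-3-en-1-yl}-2-[(triethylsilyl)oxy]-4a,5,6,7,8,8a-hexahydronaphthalen-1(2H)-one | CC1=C(CC/C(C)=C/CO[Si](CC)(CC)CC)[C@@]2(C)CCCC(C)(C)[C@@H]2C(=O)[C@H]1O[Si](CC)(CC)CC | intermediate
18 | lithium (1S,2S,4aS,8aS)-3,4a,8,8-tetramethyl-4-{(3E)-3-methyl-5-[(triethylsilyl)oxy]pent-3-en-1-yl}-2-[(triethylsilyl)oxy]-1,2,4a,5,6,7,8,8a-octahydronaphthalen-1-olate | CC1=C(CC/C(C)=C/CO[Si](CC)(CC)CC)[C@@]2(C)CCCC(C)(C)[C@@H]2[C@H]([O-])[C@H]1O[Si](CC)(CC)CC.[Li+] | intermediate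
19 | (1S,2S,4aS,8aS)-3,4a,8,8-tetramethyl-4-{(3E)-3-methyl-5-[(triethylsilyl)oxy]pent-3-en-1-yl}-2-[(triethylsilyl)oxy]-1,2,4a,5,6,7,8,8a-octahydronaphthalen-1-yl 3-methylbutanoate | CC1=C(CC/C(C)=C/CO[Si](CC)(CC)CC)[C@@]2(C)CCCC(C)(C)[C@@H]2[C@H](OC(=O)CC(C)C)[C@H]1O[Si](CC)(CC)CC | intermediate
20 | (1S,2S,4aS,8aS)-2-hydroxy-4-[(3E)-5-hydroxy-3-methylpent-3-en-1-yl]-3,4a,8,8-tetramethyl-1,2,4a,5,6,7,8,8a-octahydronaphthalen-1-yl 3-methylbutanoate | CC1=C(CC/C(C)=C/CO)[C@@]2(C)CCCC(C)(C)[C@@H]2[C@H](OC(=O)CC(C)C)[C@H]1O | target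

## Step count and risks

Total steps: 9. Longest linear sequence: 8 (steps 1, 2, 3, 4, 6, 7, 8, 9 from 3,5-dimethylphenol).

**Step 2 (most likely to fail).** The β-carbon is hindered by the neighbouring ketal carbon; 1,2-addition, reductive aromatisation of the monoketal and low enantioselectivity are the likely failures. The fallback replaces catalyst control by an auxiliary. It sets out from 2 and comes back at 6.
- Compound 2 is transketalised with (1R,2R)-1,2-diphenylethane-1,2-diol (PPTS, benzene, 60 °C, methanol removed) to the C2-symmetric spiroketal (2R,3R)-6,10-dimethyl-2,3-diphenyl-1,4-dioxaspiro[4.5]deca-6,9-dien-8-one F1, in which the two faces of each β-carbon are diastereotopic.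
- The organocopper reagent made from 4 (CuI, BF3·OEt2, THF, −78 °C) is added stoichiometrically to give (2R,3R,10S)-6,10-dimethyl-10-(4-methylpent-3-en-1-yl)-2,3-diphenyl-1,4-dioxaspiro[4.5]dec-6-en-8-one F2, purified from its C10 epimer by chromatography (the antipodal diol is used if the auxiliary favours the wrong epimer).
- Aqueous trifluoroacetic acid in THF hydrolyses the ketal to 6 and returns the diol.

**Step 3.** The protic conditions may trigger a dienone–phenol-type 1,2-shift or a carbonyl–ene closure instead of C5 alkylation. The fallback separates cation generation from enol activation. It sets out from 6 and comes back at 7, which step 3 already carries on to 8 with DBU.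
- HCl gas (CH2Cl2, 0 °C) adds to the trisubstituted alkene to give the tertiary chloride (6S)-6-(4-chloro-4-methylpentyl)-2,6-dimethylcyclohex-2-ene-1,4-dione F3.
- t-BuMe2SiOTf and Et3N convert the C6 ketone into the silyl dienol ether (6S)-4-[(tert-butyldimethylsilyl)oxy]-6-(4-chloro-4-methylpentyl)-2,6-dimethylcyclohexa-2,4-dien-1-one F4.
- TiCl4 (CH2Cl2, −78 °C) ionises the tertiary chloride and the silyl enol ether carbon C5 closes ring A (tert-alkylation of a silyl enol ether), giving 7.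

**Step 7.** The dienolate may be oxygenated at the γ-carbon or from the wrong face, and the α-ketol may isomerise before silylation. The fallback uses neutral electrophilic oxidation of a silyl dienol ether. It sets out from 14 and comes back at 17.
- Et3SiOTf (2.5 equiv) and Et3N (CH2Cl2, −78 → 0 °C) give the bis-silylated dienol ether triethyl({(4aS,8aS)-3,4a,8,8-tetramethyl-4-[(3E)-3-methyl-5-(triethylsilyloxy)pent-3-en-1-yl]-4a,5,6,7,8,8a-hexahydronaphthalen-1-yl}oxy)silane F5.
- Dimethyldioxirane (1 equiv, acetone/CH2Cl2, −78 °C) epoxidises the electron-rich C6=C7 enol ether bond from the α face, and the silyloxy epoxide rearranges with 1,4-silyl shift (Rubottom oxidation) to 17.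

Further compounds
F1 | step 2 | (2R,3R)-6,10-dimethyl-2,3-diphenyl-1,4-dioxaspiro[4.5]deca-6,9-dien-8-one | CC1=CC(=O)C=C(C)C12O[C@H](c3ccccc3)[C@@H](c3ccccc3)O2
F2 | step 2 | (2R,3R,10S)-6,10-dimethyl-10-(4-methylpent-3-en-1-yl)-2,3-diphenyl-1,4-dioxaspiro[4.5]dec-6-en-8-one | CC1=CC(=O)C[C@](C)(CCC=C(C)C)C12O[C@H](c3ccccc3)[C@@H](c3ccccc3)O2
F3 | step 3 | (6S)-6-(4-chloro-4-methylpentyl)-2,6-dimethylcyclohex-2-ene-1,4-dione | CC1=CC(=O)C[C@](C)(CCCC(C)(C)Cl)C1=O
F4 | step 3 | (6S)-4-[(tert-butyldimethylsilyl)oxy]-6-(4-chloro-4-methylpentyl)-2,6-dimethylcyclohexa-2,4-dien-1-one | CC1=CC(O[Si](C)(C)C(C)(C)C)=C[C@](C)(CCCC(C)(C)Cl)C1=O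
F5 | step 7 | triethyl({(4aS,8aS)-3,4a,8,8-tetramethyl-4-[(3E)-3-methyl-5-(triethylsilyloxy)pent-3-en-1-yl]-4a,5,6,7,8,8a-hexahydronaphthalen-1-yl}oxy)silane | CC1=C(CC/C(C)=C/CO[Si](CC)(CC)CC)[C@@]2(C)CCCC(C)(C)[C@@H]2C(O[Si](CC)(CC)CC)=C1
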